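**Plan** (atoms numbered along the carbon chain of the target, C1 = alkyne CH to C15 = CH3)

1. Cuts: first O–C10 together with C9–Br and C13–Br. This merges the oxolane (O, C7–C10) and its Z-bromopentenyl arm (C10–C13) into one eight-membered dienyl ether, the cis-2,8-disubstituted 7,8-dihydro-2H-oxocine 19, in which O–C13 is a temporary ring bond. Then C6–Cl, C3=C4 and C5–C6; then C7–C8 and O–C7 (three-atom ring expansion of 2-vinyl-2,5-dihydrofuran 5); then C11=C12 (metathesis) and O–C13 (allylic etherification).
2. Enabling feature: the ring oxygen and the bromine-bearing C13 are both 1,4 to C10, through C7–C8–C9 and through the C11=C12 Z-alkene. O, C10 and C13 can therefore share a cis-fused bicyclic oxonium ion made of the oxolane ring and a 2,5-dihydrofuran ring.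
3. Forward order: dihydrofuran ring (step 3), oxocine ring (step 4), side chain built on the oxocine (steps 6–12), then contraction of the oxocine to the oxolane while both bromine atoms enter (step 13).
4. Stereochemistry: C13 from the iridium catalyst (step 2), inverted by bromide in step 13. C7 by thermodynamic cis-equilibration against C13. C6 by chelation-controlled aldol addition, then inverted on chlorination. C9 and C10 by anti addition across the ring Z-alkene with both α-substituents on the convex face of the oxonium ion. C11=C12 is Z because it is a ring alkene; C3=C4 is Z from the Peterson olefination.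

Key step: step 13

Remark: the sense of induction of the iridium catalyst in step 2 is assigned by analogy with related alkyl-substituted allylic carbonates; the mirror-image ligand is equally available if the analogy does not hold.

**Step 1**
Reactants: 1 (E)-pent-2-en-1-ol
Product: 2 tert-butyl (E)-pent-2-en-1-yl carbonate
Conditions: Boc2O, Bu4NHSO4 (cat.), 30% aq NaOH, CH2Cl2, 0 °C to rt
Reagents that add atoms: di-tert-butyl dicarbonate, CC(C)(C)OC(=O)OC(=O)OC(C)(C)C
Why: Phase-transfer O-acylation of a primary allylic alcohol (carbonate formation) installs the leaving group for the allylic substitution; no stereocentre is involved.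

**Step 2**
Reactants: 2 tert-butyl (E)-pent-2-en-1-yl carbonate; 3 penta-1,4-dien-3-ol
Product: 4 (3S)-3-(penta-1,4-dien-3-yloxy)pent-1-ene
Conditions: 3 (3 equiv), [Ir(cod)Cl]2 (2 mol %), (R,R,R)-O,O'-(1,1'-binaphthyl-2,2'-diyl) N,N-bis(1-phenylethyl)phosphoramidite (4 mol %), K3PO4, THF, rt
Reagents that add atoms: none
Why: Iridium-catalysed asymmetric allylic etherification: the cyclometalated iridium phosphoramidite complex ionises the linear carbonate and the alkoxide attacks the ethyl-substituted allyl terminus, so the branched bis-allylic ether should form with C13 set (S) by the catalyst (the divinylcarbinol carbon is not a stereocentre).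

**Step 3**
Reactants: 4 (3S)-3-(penta-1,4-dien-3-yloxy)pent-1-ene
Product: 5 (2S)-5-ethenyl-2-ethyl-2,5-dihydrofuran (C5 epimers)
Conditions: first-generation Grubbs catalyst RuCl2(PCy3)2(=CHPh) (2 mol %), CH2Cl2 (0.05 M), 40 °C; volatile product handled as a concentrated solution
Reagents that add atoms: none
Why: Ring-closing metathesis joins the C13 vinyl group with either vinyl group of the carbinol to the five-membered ring, the only ring this triene can close, which fixes C11=C12 as a ring Z-alkene and leaves C13 untouched; the epimeric mixture at C10 does not matter because that centre becomes sp2 in step 4.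

**Step 4**
Reactants: 5 (2S)-5-ethenyl-2-ethyl-2,5-dihydrofuran (C5 epimers); 6 ethyl diazoacetate
Product: 8 ethyl (2S)-2-ethyl-7,8-dihydro-2H-oxocine-8-carboxylate (C8 epimers), via oxonium ylide 7 (not isolated)
Conditions: 6 (1.3 equiv, syringe pump), Cu(hfacac)2 (5 mol %), CH2Cl2, 40 °C
Reagents that add atoms: none
Why: The copper carbenoid from 6 is captured by the ether oxygen and ylide 7 should undergo the [2,3]-sigmatropic three-atom ring expansion established for 2-vinyl cyclic ethers (C7–C8 forms, the doubly allylic O–C10 bond breaks, and the new C9=C10 alkene must be Z inside the eight-membered ring); C13 is untouched and C7 forms without control, to be corrected in step 5.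

**Step 5**
Reactants: 8 ethyl (2S)-2-ethyl-7,8-dihydro-2H-oxocine-8-carboxylate (C8 epimers)
Product: 9 ethyl (2S,8S)-2-ethyl-7,8-dihydro-2H-oxocine-8-carboxylate (cis)
Conditions: NaOEt (0.2 equiv), EtOH, rt
Reagents that add atoms: none
Why: Base-mediated epimerisation α to the ester through the enolate (ethoxide matches the ester); thermodynamic control is expected to favour the cis isomer with both α,α'-substituents pseudo-equatorial, as is general for medium-ring ethers, which sets C7 (S) relative to the non-acidic C13.

**Step 6**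
Reactants: 9 ethyl (2S,8S)-2-ethyl-7,8-dihydro-2H-oxocine-8-carboxylate
Product: 10 (2S,8S)-2-ethyl-7,8-dihydro-2H-oxocine-8-carbaldehyde
Conditions: DIBAL-H (1.1 equiv), CH2Cl2, −78 °C; MeOH then aq Rochelle salt
Reagents that add atoms: none
Why: Partial reduction of an α-alkoxy ester with DIBAL-H stops at the aldehyde because the chelated tetrahedral aluminium intermediate survives at −78 °C; C7 is retained, and the cis aldehyde is also the thermodynamic epimer.

**Step 7**
Reactants: 10 (2S,8S)-2-ethyl-7,8-dihydro-2H-oxocine-8-carbaldehyde; 11 1-(tert-butyldimethylsilyloxy)-1-methoxyethene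
Product: 12 methyl (3S)-3-[(2S,8S)-2-ethyl-7,8-dihydro-2H-oxocin-8-yl]-3-hydroxypropanoate
Conditions: 11 (2 equiv), MgBr2·OEt2 (3 equiv), CH2Cl2, −78 to −40 °C; aq NaHCO3
Reagents that add atoms: none
Why: Chelation-controlled Mukaiyama aldol addition: magnesium bridges the aldehyde oxygen and the ring oxygen, and the ketene acetal attacks the carbonyl face on the side of the C7 hydrogen (away from C8), which should give the 6,7-syn adduct with C6 (S).

**Step 8**
Reactants: 12 methyl (3S)-3-[(2S,8S)-2-ethyl-7,8-dihydro-2H-oxocin-8-yl]-3-hydroxypropanoate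
Product: 13 methyl (3S)-3-(tert-butyldimethylsilyloxy)-3-[(2S,8S)-2-ethyl-7,8-dihydro-2H-oxocin-8-yl]propanoate
Conditions: TBSOTf, 2,6-lutidine, CH2Cl2, −78 °C
Reagents that add atoms: tert-butyldimethylsilyl triflate, CC(C)(C)[Si](C)(C)OS(=O)(=O)C(F)(F)F
Why: Silylation of the secondary alcohol under buffered conditions protects C6–OH against β-elimination and over-reduction in the next steps; no stereocentre changes.

**Step 9**
Reactants: 13 methyl (3S)-3-(tert-butyldimethylsilyloxy)-3-[(2S,8S)-2-ethyl-7,8-dihydro-2H-oxocin-8-yl]propanoate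
Product: 14 (3S)-3-(tert-butyldimethylsilyloxy)-3-[(2S,8S)-2-ethyl-7,8-dihydro-2H-oxocin-8-yl]propanal
Conditions: DIBAL-H (1.1 equiv), CH2Cl2, −78 °C; aq Rochelle salt
Reagents that add atoms: none
Why: Partial DIBAL-H reduction of a β-silyloxy methyl ester to the aldehyde at low temperature; a β-silyloxy aldehyde is used because the β-chloro aldehyde would lose HCl, so chlorine is introduced later.

**Step 10**
Reactants: 14 (3S)-3-(tert-butyldimethylsilyloxy)-3-[(2S,8S)-2-ethyl-7,8-dihydro-2H-oxocin-8-yl]propanal; 15 1,3-bis(triisopropylsilyl)propyne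
Product: 17 tert-butyl{[(1S,3Z)-1-[(2S,8S)-2-ethyl-7,8-dihydro-2H-oxocin-8-yl]-6-(triisopropylsilyl)hex-3-en-5-yn-1-yl]oxy}dimethylsilane, via lithium β-silyl alkoxide 16 (not isolated)
Conditions: 15 (1.3 equiv), n-BuLi, THF, −20 °C; then 14, −78 °C to rt
Reagents that add atoms: none
Why: Peterson olefination with the lithiated bis(silyl)propyne: addition to the aldehyde and syn-elimination of the bulky silanolate from adduct 16 should give the Z-enyne (C3=C4), with the alkyne left silyl-protected.

**Step 11**
Reactants: 17 tert-butyl{[(1S,3Z)-1-[(2S,8S)-2-ethyl-7,8-dihydro-2H-oxocin-8-yl]-6-(triisopropylsilyl)hex-3-en-5-yn-1-yl]oxy}dimethylsilane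
Product: 18 (1S,3Z)-1-[(2S,8S)-2-ethyl-7,8-dihydro-2H-oxocin-8-yl]hex-3-en-5-yn-1-ol
Conditions: TBAF (3 equiv), THF, 0 °C to rt
Reagents that add atoms: none
Why: Fluoride-mediated desilylation removes the alkynyl silane and the silyl ether in one operation; the base-stable dienyl ether and all stereocentres are unaffected.

**Step 12**
Reactants: 18 (1S,3Z)-1-[(2S,8S)-2-ethyl-7,8-dihydro-2H-oxocin-8-yl]hex-3-en-5-yn-1-ol
Product: 19 (2S,8S)-8-[(1R,3Z)-1-chlorohex-3-en-5-yn-1-yl]-2-ethyl-7,8-dihydro-2H-oxocine
Conditions: CCl4, P(n-Oct)3, toluene, 60 °C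
Reagents that add atoms: carbon tetrachloride, ClC(Cl)(Cl)Cl
Why: Appel reaction: the alkoxyphosphonium ion of the secondary alcohol next to the ring oxygen is displaced by chloride in an SN2 process under neutral conditions, which inverts C6 from (S) to the required (R).

**Step 13**
Reactants: 19 (2S,8S)-8-[(1R,3Z)-1-chlorohex-3-en-5-yn-1-yl]-2-ethyl-7,8-dihydro-2H-oxocine
Product: 21 (2R,3R,5S)-3-bromo-2-[(1Z,3R)-3-bromopent-1-en-1-yl]-5-[(1R,3Z)-1-chlorohex-3-en-5-yn-1-yl]oxolane, via bicyclic oxonium bromide 20 (not isolated)
Conditions: Br2 (1.0 equiv, dilute, dropwise), 2,6-di-tert-butyl-4-methylpyridine (0.2 equiv), CH2Cl2 (0.01 M), −78 °C, dark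
Reagents that add atoms: bromine, BrBr
Why: Br2 delivers Br+ to C9, the terminus of the ring diene remote from the inductively deactivating C13–O bond, on the peripheral face; the ring oxygen, held 1,4 to C10, attacks C10 transannularly anti to the bromine to give the cis-fused oxonium ion 20, and the liberated bromide opens it by SN2 at the allylic carbon C13, which cleaves the temporary O–C13 bond. The closest known reaction type is the bromonium-induced transannular oxonium ion formation–fragmentation of unsaturated medium-ring ethers, the intramolecular relative of dealkylative haloetherification of alkenyl ethers. The oxolane ring (O, C7–C10) closes in a 5-endo mode with respect to the C9=C10 bond, and the same bond formation closes the 2,5-dihydrofuran ring (O, C10–C13) of the oxonium ion, which is opened again. C9 and C10 follow from anti addition across the ring-enforced Z-alkene (Br cis to C11) and from the cis-2,8 relationship of 19, which lets both α-substituents sit on the convex face of the oxonium ion so that C11 ends trans to the C7 side chain; C13 is set by inversion of the (13S)-ether, and C11=C12 stays Z because it is part of a five-membered ring until the last bond breaks. The step needs site selectivity for the diene over the electron-poorer enyne, and for opening at C13 over C7 and C10: the first should come from the higher nucleophilicity of the dienyl ether assisted by the oxygen, the second from allylic activation of C13, from the β-chlorine and branching that deactivate C7, and from the reversibility of attack at C10, which only returns ring dibromides that can re-ionise.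

**Compound list**
1 | (E)-pent-2-en-1-ol | CC/C=C/CO | starting material
2 | tert-butyl (E)-pent-2-en-1-yl carbonate | CC/C=C/COC(=O)OC(C)(C)C | intermediate
3 | penta-1,4-dien-3-ol | C=CC(O)C=C | starting material
4 | (3S)-3-(penta-1,4-dien-3-yloxy)pent-1-ene | CC[C@@H](C=C)OC(C=C)C=C | intermediate
5 | (2S)-5-ethenyl-2-ethyl-2,5-dihydrofuran (C5 epimers) | CC[C@H]1C=CC(C=C)O1 | intermediate
6 | ethyl diazoacetate | CCOC(=O)C=[N+]=[N-] | starting material
7 | oxonium ylide from 5 and the carbene of 6 (not isolated) | CC[C@H]1C=CC(C=C)[O+]1[CH-]C(=O)OCC | intermediate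
8 | ethyl (2S)-2-ethyl-7,8-dihydro-2H-oxocine-8-carboxylate (C8 epimers) | CCOC(=O)C1C/C=C\C=C/[C@H](CC)O1 | intermediate
9 | ethyl (2S,8S)-2-ethyl-7,8-dihydro-2H-oxocine-8-carboxylate | CCOC(=O)[C@@H]1C/C=C\C=C/[C@H](CC)O1 | intermediate
10 | (2S,8S)-2-ethyl-7,8-dihydro-2H-oxocine-8-carbaldehyde | O=C[C@@H]1C/C=C\C=C/[C@H](CC)O1 | intermediate
11 | 1-(tert-butyldimethylsilyloxy)-1-methoxyethene | C=C(OC)O[Si](C)(C)C(C)(C)C | starting material
12 | methyl (3S)-3-[(2S,8S)-2-ethyl-7,8-dihydro-2H-oxocin-8-yl]-3-hydroxypropanoate | COC(=O)C[C@H](O)[C@@H]1C/C=C\C=C/[C@H](CC)O1 | intermediate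
13 | methyl (3S)-3-(tert-butyldimethylsilyloxy)-3-[(2S,8S)-2-ethyl-7,8-dihydro-2H-oxocin-8-yl]propanoate | COC(=O)C[C@H](O[Si](C)(C)C(C)(C)C)[C@@H]1C/C=C\C=C/[C@H](CC)O1 | intermediate
14 | (3S)-3-(tert-butyldimethylsilyloxy)-3-[(2S,8S)-2-ethyl-7,8-dihydro-2H-oxocin-8-yl]propanal | O=CC[C@H](O[Si](C)(C)C(C)(C)C)[C@@H]1C/C=C\C=C/[C@H](CC)O1 | intermediate
15 | 1,3-bis(triisopropylsilyl)propyne | CC(C)[Si](C(C)C)(C(C)C)CC#C[Si](C(C)C)(C(C)C)C(C)C | starting material
16 | lithium β-silyl alkoxide from 14 and lithiated 15 (not isolated; the two new centres are transient) | CC(C)[Si](C(C)C)(C(C)C)C#CC([Si](C(C)C)(C(C)C)C(C)C)C([O-])C[C@H](O[Si](C)(C)C(C)(C)C)[C@@H]1C/C=C\C=C/[C@H](CC)O1.[Li+] | intermediate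
17 | tert-butyl{[(1S,3Z)-1-[(2S,8S)-2-ethyl-7,8-dihydro-2H-oxocin-8-yl]-6-(triisopropylsilyl)hex-3-en-5-yn-1-yl]oxy}dimethylsilane | CC(C)[Si](C(C)C)(C(C)C)C#C/C=C\C[C@H](O[Si](C)(C)C(C)(C)C)[C@@H]1C/C=C\C=C/[C@H](CC)O1 | intermediate
18 | (1S,3Z)-1-[(2S,8S)-2-ethyl-7,8-dihydro-2H-oxocin-8-yl]hex-3-en-5-yn-1-ol | C#C/C=C\C[C@H](O)[C@@H]1C/C=C\C=C/[C@H](CC)O1 | intermediate
19 | (2S,8S)-8-[(1R,3Z)-1-chlorohex-3-en-5-yn-1-yl]-2-ethyl-7,8-dihydro-2H-oxocine | C#C/C=C\C[C@@H](Cl)[C@@H]1C/C=C\C=C/[C@H](CC)O1 | intermediate
20 | cis-fused bicyclic oxonium bromide (O bonded to C7, C10 and C13; not isolated) | C#C/C=C\C[C@@H](Cl)[C@@H]1C[C@@H](Br)[C@H]2C=C[C@H](CC)[O+]12.[Br-] | intermediate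
21 | (2R,3R,5S)-3-bromo-2-[(1Z,3R)-3-bromopent-1-en-1-yl]-5-[(1R,3Z)-1-chlorohex-3-en-5-yn-1-yl]oxolane | C#C/C=C\C[C@@H](Cl)[C@@H]1C[C@@H](Br)[C@@H](/C=C\[C@H](Br)CC)O1 | target

**Count**
Total steps: 13. Longest linear sequence: 13 steps (1 to 21); 3, 6, 11 and 15 enter as purchased.

**Steps most likely to fail**

1. Step 13. What may go wrong: electrophilic attack of bromine at the free Z-enyne, capture of the bromo-allyl cation by bromide before the ring oxygen closes, or acid-promoted ionisation of the dienyl ether. Fallback (sets out from 17, returns at 21): the ring contraction is moved ahead of the alkyne unmasking, so that it runs on a substrate whose enyne is shielded and deactivated by the bulky silyl group and which has no free alkyne C–H. HF·pyridine buffered with pyridine in THF should cleave only the secondary silyl ether of 17 to give the C1-silylated enynol F1. Chlorination as in step 12 should give the C1-silylated chloride F2. Bromination under the conditions of step 13 should give the C1-silylated target F3. TBAF buffered with acetic acid at 0 °C then removes the alkynyl silane to reach 21. Chlorination stays before bromination because a phosphine would quaternise the allylic bromide.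

2. Step 4. What may go wrong: cyclopropanation of the vinyl group by the mono-acceptor carbenoid, or a [1,2]-shift or ionisation of the doubly allylic C–O bond of the ylide, outrunning the [2,3]-shift. Fallback (sets out from 5, returns at 8): an acceptor/acceptor carbene is used, which strongly prefers ylide formation over cyclopropanation and gives a stabilised ylide, and the surplus ester is removed afterwards. Allyl ethyl diazomalonate with Cu(hfacac)2 in CH2Cl2 should convert 5 into the ring-expanded geminal diester 8-allyl 8-ethyl (2S)-2-ethyl-2H-oxocine-8,8(7H)-dicarboxylate F4. Deallylation–decarboxylation with Pd(PPh3)4 (zerovalent palladium), HCO2H and Et3N in THF with gentle warming then gives the mono-ester 8, which enters step 5.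

3. Step 7. What may go wrong: ionisation of the doubly allylic ring C–O bond by the Lewis acid, or loss of facial preference if the hindered ring oxygen chelates poorly. Fallback (sets out from 10, returns at 12): substrate control is replaced by reagent control. Roskamp homologation of 10 with methyl diazoacetate and SnCl2 (cat.) in CH2Cl2 should give the β-keto ester methyl 3-[(2S,8S)-2-ethyl-7,8-dihydro-2H-oxocin-8-yl]-3-oxopropanoate F5. Asymmetric transfer hydrogenation with RuCl(p-cymene)[(S,S)-TsDPEN] in HCO2H/Et3N, using the catalyst enantiomer that delivers the (3S)-carbinol, then gives 12.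

**Further compounds**
F1 | step 13 | (1S,3Z)-1-[(2S,8S)-2-ethyl-7,8-dihydro-2H-oxocin-8-yl]-6-(triisopropylsilyl)hex-3-en-5-yn-1-ol | CC(C)[Si](C(C)C)(C(C)C)C#C/C=C\C[C@H](O)[C@@H]1C/C=C\C=C/[C@H](CC)O1
F2 | step 13 | {(3Z,6R)-6-chloro-6-[(2S,8S)-2-ethyl-7,8-dihydro-2H-oxocin-8-yl]hex-3-en-1-yn-1-yl}triisopropylsilane | CC(C)[Si](C(C)C)(C(C)C)C#C/C=C\C[C@@H](Cl)[C@@H]1C/C=C\C=C/[C@H](CC)O1
F3 | step 13 | {(3Z,6R)-6-[(2S,4R,5R)-4-bromo-5-[(1Z,3R)-3-bromopent-1-en-1-yl]oxolan-2-yl]-6-chlorohex-3-en-1-yn-1-yl}triisopropylsilane | CC(C)[Si](C(C)C)(C(C)C)C#C/C=C\C[C@@H](Cl)[C@@H]1C[C@@H](Br)[C@@H](/C=C\[C@H](Br)CC)O1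
F4 | step 4 | 8-allyl 8-ethyl (2S)-2-ethyl-2H-oxocine-8,8(7H)-dicarboxylate (C8 epimers) | CCOC(=O)C1(C(=O)OCC=C)C/C=C\C=C/[C@H](CC)O1
F5 | step 7 | methyl 3-[(2S,8S)-2-ethyl-7,8-dihydro-2H-oxocin-8-yl]-3-oxopropanoate | COC(=O)CC(=O)[C@@H]1C/C=C\C=C/[C@H](CC)O1
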